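**Retrosynthetic overview**

- Feature: the 5,6-dihydro-2H-pyran-2-one ring O1–C2(=O)–C3=C4–C5–C6 has one stereocentre, C6 (S), which carries the (Z)-C1'=C2' chain (C1'–C10'; OH on C4', C6', C8'; phenyl on C10'). The ring is read as the oxidised oxa-[4+2] adduct of 1-methoxybutadiene (C2–C5) and a C6 aldehyde.
- Lactone 26 ⇐ cis-2-methoxy-6-alkynyl-5,6-dihydro-2H-pyran 22 (semi-reduction, acetal hydrolysis, lactol oxidation, deprotection) ⇐ catalytic asymmetric hetero-Diels–Alder of ynal 20 with diene 21, forming C5–C6 and O1–C2.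
- Ynal 20 ⇐ formylation of alkyne 17 ⇐ catalyst-controlled propargylation (C4') of acetonide aldehyde 13 ⇐ two allylboration/ozonolysis rounds on 3-phenylpropanal (C8', then C6' anti).
- Ring order: the 1,3-dioxane protecting ring (step 5), then the pyran ring (step 10), the only ring of the target that the route builds.

Key step: step 10

Assumption: (R)-TRIP, that is (R)-3,3'-bis(2,4,6-triisopropylphenyl)-1,1'-binaphthyl-2,2'-diyl hydrogen phosphate, is taken to deliver the boron-bound group to the Re face of an aldehyde and (S)-TRIP to the Si face. CrCl(L), with L the dianion of (1S,2R)-1-{[3-(1-adamantyl)-2-hydroxy-5-methylbenzylidene]amino}indan-2-ol (trivalent chromium), is taken to give the 6S dihydropyran. Should a sense prove reversed, the mirror-image catalyst is used and nothing else changes.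

**Route**

Step 1
Reactants: 1 3-phenylpropanal; 2 allylboronic acid pinacol ester
Product: 4 (3R)-1-phenylhex-5-en-3-ol, via pinacol borate ester 3 (not isolated)
Conditions: (S)-TRIP (5 mol%), toluene, −30 °C; aq. NaHCO3 work-up
Reagents that add atoms: none
Why: Chiral phosphoric acid-catalysed allylboration runs through a closed chair transition state in which the acid hydrogen-bonds to a boronate oxygen and to the formyl hydrogen, so the (S)-catalyst should direct Si-face allyl transfer and set C8' as R.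

Step 2
Reactants: 4 (3R)-1-phenylhex-5-en-3-ol
Product: 5 tert-butyldimethyl{[(3R)-1-phenylhex-5-en-3-yl]oxy}silane
Conditions: TBSCl, imidazole, DMF, rt
Reagents that add atoms: tert-butyldimethylsilyl chloride, CC(C)(C)[Si](C)(C)Cl
Why: Imidazole-promoted silylation of an unhindered secondary alcohol is routine and leaves C8' untouched.

Step 3
Reactants: 5 tert-butyldimethyl{[(3R)-1-phenylhex-5-en-3-yl]oxy}silane
Product: 7 (3R)-3-[(tert-butyldimethylsilyl)oxy]-5-phenylpentanal, via secondary ozonide 6 (not isolated)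
Conditions: O3, CH2Cl2, −78 °C; then PPh3, −78 °C → rt
Reagents that add atoms: ozone, [O-][O+]=O
Why: Ozonolysis with reductive work-up cleaves the terminal alkene to the aldehyde (C6') without affecting the silyl ether, the phenyl ring or C8'.

Step 4
Reactants: 7 (3R)-3-[(tert-butyldimethylsilyl)oxy]-5-phenylpentanal; 2 allylboronic acid pinacol ester
Product: 9 (4R,6R)-6-[(tert-butyldimethylsilyl)oxy]-8-phenyloct-1-en-4-ol, via pinacol borate ester 8 (not isolated)
Conditions: (R)-TRIP (5 mol%), toluene, −30 °C; aq. NaHCO3 work-up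
Reagents that add atoms: none
Why: A second chiral phosphoric acid-catalysed allylboration, now with the (R)-catalyst for Re-face transfer, should set C6' anti to C8' under catalyst control, since the β-silyloxy centre exerts little 1,3-induction in the closed transition state.

Step 5
Reactants: 9 (4R,6R)-6-[(tert-butyldimethylsilyl)oxy]-8-phenyloct-1-en-4-ol
Product: 11 (4R,6R)-2,2-dimethyl-4-(2-phenylethyl)-6-(prop-2-en-1-yl)-1,3-dioxane, via anti diol 10 (not isolated)
Conditions: TsOH·H2O (cat.), MeOH, rt; evaporate; then Me2C(OMe)2, acetone, rt; Et3N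
Reagents that add atoms: 2,2-dimethoxypropane, COC(C)(C)OC
Why: Acid-catalysed methanolysis of the silyl ether followed by transacetalisation with 2,2-dimethoxypropane gives the anti-1,3-diol acetonide without touching either carbinol centre.

Step 6
Reactants: 11 (4R,6R)-2,2-dimethyl-4-(2-phenylethyl)-6-(prop-2-en-1-yl)-1,3-dioxane
Product: 13 2-[(4S,6R)-2,2-dimethyl-6-(2-phenylethyl)-1,3-dioxan-4-yl]acetaldehyde, via secondary ozonide 12 (not isolated)
Conditions: O3, CH2Cl2, −78 °C; then PPh3, −78 °C → rt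
Reagents that add atoms: ozone, [O-][O+]=O
Why: Ozonolysis with reductive work-up unmasks the C4' aldehyde; the acetonide is inert under these neutral conditions.

Step 7
Reactants: 13 2-[(4S,6R)-2,2-dimethyl-6-(2-phenylethyl)-1,3-dioxan-4-yl]acetaldehyde; 14 allenylboronic acid pinacol ester
Product: 16 (2R)-1-[(4R,6R)-2,2-dimethyl-6-(2-phenylethyl)-1,3-dioxan-4-yl]pent-4-yn-2-ol, via pinacol borate ester 15 (not isolated)
Conditions: (R)-TRIP (10 mol%), 4 Å MS, toluene, −20 °C; aq. NaHCO3 work-up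
Reagents that add atoms: none
Why: Chiral phosphoric acid-catalysed propargylation with the allenylboronate proceeds by SE2' transfer through the same kind of chair transition state as the allylboration, so Re-face addition under the (R)-catalyst should set C4' as R, syn to C6'.

Step 8
Reactants: 16 (2R)-1-[(4R,6R)-2,2-dimethyl-6-(2-phenylethyl)-1,3-dioxan-4-yl]pent-4-yn-2-ol
Product: 17 tert-butyl({(2R)-1-[(4S,6R)-2,2-dimethyl-6-(2-phenylethyl)-1,3-dioxan-4-yl]pent-4-yn-2-yl}oxy)dimethylsilane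
Conditions: TBSOTf, 2,6-lutidine, CH2Cl2, −78 → 0 °C
Reagents that add atoms: tert-butyldimethylsilyl trifluoromethanesulfonate, CC(C)(C)[Si](C)(C)OS(=O)(=O)C(F)(F)F
Why: Silylation with the silyl triflate and a hindered base protects the secondary alcohol quickly at low temperature, where the acetonide and the terminal alkyne are unaffected.

Step 9
Reactants: 17 tert-butyl({(2R)-1-[(4S,6R)-2,2-dimethyl-6-(2-phenylethyl)-1,3-dioxan-4-yl]pent-4-yn-2-yl}oxy)dimethylsilane
Product: 20 (5R)-5-[(tert-butyldimethylsilyl)oxy]-6-[(4S,6R)-2,2-dimethyl-6-(2-phenylethyl)-1,3-dioxan-4-yl]hex-2-ynal, via lithium acetylide 18 (not isolated), via lithium hemiaminal alkoxide 19 (not isolated)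
Conditions: n-BuLi, THF, −78 °C; DMF, −78 → 0 °C; inverse quench into cold aq. KH2PO4/MTBE
Reagents that add atoms: N,N-dimethylformamide, CN(C)C=O
Why: Formylation of the lithium acetylide with DMF holds the aldehyde as its hemiaminal alkoxide until the buffered inverse quench, which releases the ynal while keeping dimethylamine protonated so that it cannot add to the triple bond.

Step 10
Reactants: 20 (5R)-5-[(tert-butyldimethylsilyl)oxy]-6-[(4S,6R)-2,2-dimethyl-6-(2-phenylethyl)-1,3-dioxan-4-yl]hex-2-ynal; 21 (E)-1-methoxybuta-1,3-diene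
Product: 22 (2R,6S)-6-{(4R)-4-[(tert-butyldimethylsilyl)oxy]-5-[(4S,6R)-2,2-dimethyl-6-(2-phenylethyl)-1,3-dioxan-4-yl]pent-1-yn-1-yl}-2-methoxy-5,6-dihydro-2H-pyran (2,6-cis)
Conditions: CrCl(L) (5 mol%; L as defined above), powdered 4 Å MS, 21 (2 equiv), TBME, rt
Reagents that add atoms: none
Why: The formyl oxygen of 20 binds the Lewis-acidic trivalent chromium centre and the electron-rich diene adds in a concerted, asynchronous oxa-[4+2] cycloaddition in which C5–C6 bonding runs ahead of O1–C2; the closest known reaction type is the chromium Schiff-base-catalysed hetero-Diels–Alder reaction of 1-alkoxybutadienes with aldehydes, conjugated ynals included. The dihydropyran ring (O1, C2–C6) closes by intermolecular [4+2] cycloaddition, both ring bonds forming in the one step. C6 is set by the catalyst, which should leave the Si face of the formyl group open and give 6S whatever the remote C4', C6' and C8' centres prefer; C2 follows from the endo approach (cis to C6) and is erased at the lactone stage. The step needs enantiofacial, regio- and chemoselectivity: the methoxy group polarises the diene so that its unsubstituted terminus attacks the carbonyl carbon, and metal activation of C=O makes it, not the C≡C bond, the 2π partner. The ynal is slim and has no enolisable α-hydrogen, and its silyl ether and acetonide oxygens are hindered and remote, so they should not compete for the metal.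

Step 11
Reactants: 22 (2R,6S)-6-{(4R)-4-[(tert-butyldimethylsilyl)oxy]-5-[(4S,6R)-2,2-dimethyl-6-(2-phenylethyl)-1,3-dioxan-4-yl]pent-1-yn-1-yl}-2-methoxy-5,6-dihydro-2H-pyran
Product: 23 (2R,6S)-6-{(1Z,4R)-4-[(tert-butyldimethylsilyl)oxy]-5-[(4S,6R)-2,2-dimethyl-6-(2-phenylethyl)-1,3-dioxan-4-yl]pent-1-en-1-yl}-2-methoxy-5,6-dihydro-2H-pyran
Conditions: H2 (1 atm), Pd/CaCO3 poisoned with Pb(OAc)2, quinoline, EtOAc, rt, stopped at one equivalent
Reagents that add atoms: none
Why: Lindlar semi-hydrogenation adds hydrogen syn to the alkyne to give the Z C1'=C2' alkene, and the poisoned catalyst should leave the ring alkene, the acetal and the phenyl ring alone.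

Step 12
Reactants: 23 (2R,6S)-6-{(1Z,4R)-4-[(tert-butyldimethylsilyl)oxy]-5-[(4S,6R)-2,2-dimethyl-6-(2-phenylethyl)-1,3-dioxan-4-yl]pent-1-en-1-yl}-2-methoxy-5,6-dihydro-2H-pyran
Product: 24 (6S)-6-{(1Z,4R)-4-[(tert-butyldimethylsilyl)oxy]-5-[(4S,6R)-2,2-dimethyl-6-(2-phenylethyl)-1,3-dioxan-4-yl]pent-1-en-1-yl}-5,6-dihydro-2H-pyran-2-ol (anomer mixture)
Conditions: PPTS (cat.), acetone/H2O (10:1), rt
Reagents that add atoms: water, O
Why: Mild acid hydrolysis of the allylic anomeric acetal goes through a conjugated oxocarbenium ion far more readily than cleavage of the silyl ether, and acetone as solvent should hold the acetonide in place by mass action.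

Step 13
Reactants: 24 (6S)-6-{(1Z,4R)-4-[(tert-butyldimethylsilyl)oxy]-5-[(4S,6R)-2,2-dimethyl-6-(2-phenylethyl)-1,3-dioxan-4-yl]pent-1-en-1-yl}-5,6-dihydro-2H-pyran-2-ol
Product: 25 (6S)-6-{(1Z,4R)-4-[(tert-butyldimethylsilyl)oxy]-5-[(4S,6R)-2,2-dimethyl-6-(2-phenylethyl)-1,3-dioxan-4-yl]pent-1-en-1-yl}-5,6-dihydro-2H-pyran-2-one
Conditions: activated MnO2 (excess), CH2Cl2, rt
Reagents that add atoms: none
Why: MnO2 oxidation of an allylic hemiacetal gives the α,β-unsaturated δ-lactone under neutral conditions that spare the Z alkene, the silyl ether and the acetonide.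

Step 14
Reactants: 25 (6S)-6-{(1Z,4R)-4-[(tert-butyldimethylsilyl)oxy]-5-[(4S,6R)-2,2-dimethyl-6-(2-phenylethyl)-1,3-dioxan-4-yl]pent-1-en-1-yl}-5,6-dihydro-2H-pyran-2-one
Product: 26 (6S)-6-[(1Z,4R,6S,8R)-4,6,8-trihydroxy-10-phenyldec-1-en-1-yl]-5,6-dihydro-2H-pyran-2-one
Conditions: 48% aq. HF, MeCN, 0 °C → rt
Reagents that add atoms: none
Why: Aqueous HF in acetonitrile should cleave the secondary silyl ether by fluoride-assisted desilylation and hydrolyse the strained anti acetonide, while being mild enough for the unsaturated lactone and the Z alkene.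

**Compound list**

1 | 3-phenylpropanal | O=CCCc1ccccc1 | starting material
2 | allylboronic acid pinacol ester | C=CCB1OC(C)(C)C(C)(C)O1 | starting material
3 | pinacol borate ester of 4, (R)-configured | C=CC[C@H](OB1OC(C)(C)C(C)(C)O1)CCc1ccccc1 | intermediate (not isolated)
4 | (3R)-1-phenylhex-5-en-3-ol | C=CC[C@H](O)CCc1ccccc1 | intermediate
5 | tert-butyldimethyl{[(3R)-1-phenylhex-5-en-3-yl]oxy}silane | C=CC[C@H](O[Si](C)(C)C(C)(C)C)CCc1ccccc1 | intermediate
6 | secondary ozonide of 5, 3-[(2R)-2-silyloxy-4-phenylbutyl]-1,2,4-trioxolane (ring carbon unassigned) | C1(C[C@H](O[Si](C)(C)C(C)(C)C)CCc2ccccc2)OCOO1 | intermediate (not isolated)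
7 | (3R)-3-[(tert-butyldimethylsilyl)oxy]-5-phenylpentanal | O=CC[C@H](O[Si](C)(C)C(C)(C)C)CCc1ccccc1 | intermediate
8 | pinacol borate ester of 9 | C=CC[C@@H](OB1OC(C)(C)C(C)(C)O1)C[C@H](O[Si](C)(C)C(C)(C)C)CCc1ccccc1 | intermediate (not isolated)
9 | (4R,6R)-6-[(tert-butyldimethylsilyl)oxy]-8-phenyloct-1-en-4-ol | C=CC[C@@H](O)C[C@H](O[Si](C)(C)C(C)(C)C)CCc1ccccc1 | intermediate
10 | (4R,6R)-8-phenyloct-1-ene-4,6-diol (anti) | C=CC[C@@H](O)C[C@H](O)CCc1ccccc1 | intermediate (not isolated)
11 | (4R,6R)-2,2-dimethyl-4-(2-phenylethyl)-6-(prop-2-en-1-yl)-1,3-dioxane | C=CC[C@@H]1C[C@H](OC(C)(C)O1)CCc1ccccc1 | intermediate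
12 | secondary ozonide of 11 (1,2,4-trioxolane, ring carbon unassigned) | C1(C[C@@H]2C[C@H](OC(C)(C)O2)CCc3ccccc3)OCOO1 | intermediate (not isolated)
13 | 2-[(4S,6R)-2,2-dimethyl-6-(2-phenylethyl)-1,3-dioxan-4-yl]acetaldehyde | O=CC[C@@H]1C[C@H](OC(C)(C)O1)CCc1ccccc1 | intermediate
14 | allenylboronic acid pinacol ester | C=C=CB1OC(C)(C)C(C)(C)O1 | starting material
15 | pinacol borate ester of 16 | C#CC[C@@H](OB1OC(C)(C)C(C)(C)O1)C[C@@H]2C[C@H](OC(C)(C)O2)CCc2ccccc2 | intermediate (not isolated)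
16 | (2R)-1-[(4R,6R)-2,2-dimethyl-6-(2-phenylethyl)-1,3-dioxan-4-yl]pent-4-yn-2-ol | C#CC[C@@H](O)C[C@@H]1C[C@H](OC(C)(C)O1)CCc1ccccc1 | intermediate
17 | tert-butyl({(2R)-1-[(4S,6R)-2,2-dimethyl-6-(2-phenylethyl)-1,3-dioxan-4-yl]pent-4-yn-2-yl}oxy)dimethylsilane | C#CC[C@@H](O[Si](C)(C)C(C)(C)C)C[C@@H]1C[C@H](OC(C)(C)O1)CCc1ccccc1 | intermediate
18 | lithium acetylide of 17 | [Li]C#CC[C@@H](O[Si](C)(C)C(C)(C)C)C[C@@H]1C[C@H](OC(C)(C)O1)CCc1ccccc1 | intermediate (not isolated)
19 | lithium hemiaminal alkoxide (DMF adduct of 18) | CN(C)C(O[Li])C#CC[C@@H](O[Si](C)(C)C(C)(C)C)C[C@@H]1C[C@H](OC(C)(C)O1)CCc1ccccc1 | intermediate (not isolated)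
20 | (5R)-5-[(tert-butyldimethylsilyl)oxy]-6-[(4S,6R)-2,2-dimethyl-6-(2-phenylethyl)-1,3-dioxan-4-yl]hex-2-ynal | O=CC#CC[C@@H](O[Si](C)(C)C(C)(C)C)C[C@@H]1C[C@H](OC(C)(C)O1)CCc1ccccc1 | intermediate
21 | (E)-1-methoxybuta-1,3-diene | CO/C=C/C=C | starting material
22 | (2R,6S)-cis-6-alkynyl-2-methoxy-5,6-dihydro-2H-pyran (full name in step 10) | CO[C@H]1C=CC[C@@H](C#CC[C@@H](O[Si](C)(C)C(C)(C)C)C[C@@H]2C[C@H](OC(C)(C)O2)CCc2ccccc2)O1 | intermediate
23 | (2R,6S)-cis-6-[(1Z)-alkenyl]-2-methoxy-5,6-dihydro-2H-pyran (full name in step 11) | CO[C@H]1C=CC[C@@H](/C=C\C[C@@H](O[Si](C)(C)C(C)(C)C)C[C@@H]2C[C@H](OC(C)(C)O2)CCc2ccccc2)O1 | intermediate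
24 | (6S)-6-[(1Z)-alkenyl]-5,6-dihydro-2H-pyran-2-ol, anomer mixture (full name in step 12) | OC1C=CC[C@@H](/C=C\C[C@@H](O[Si](C)(C)C(C)(C)C)C[C@@H]2C[C@H](OC(C)(C)O2)CCc2ccccc2)O1 | intermediate
25 | (6S)-6-[(1Z)-alkenyl]-5,6-dihydro-2H-pyran-2-one, silyl ether and acetonide in place (full name in step 13) | O=C1C=CC[C@@H](/C=C\C[C@@H](O[Si](C)(C)C(C)(C)C)C[C@@H]2C[C@H](OC(C)(C)O2)CCc2ccccc2)O1 | intermediate
26 | (6S)-6-[(1Z,4R,6S,8R)-4,6,8-trihydroxy-10-phenyldec-1-en-1-yl]-5,6-dihydro-2H-pyran-2-one | O=C1C=CC[C@@H](/C=C\C[C@@H](O)C[C@@H](O)C[C@H](O)CCc2ccccc2)O1 | target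

**Step count**

Total step count: 14. Longest linear sequence: 14 steps (1 → 26).

**Steps most likely to fail**

1. Step 10. The bulky, polyoxygenated ynal may turn over slowly, the catalyst may discriminate the formyl faces poorly, and the diene may oligomerise before it is consumed. The fallback sets C6 by allylboration and closes the lactone by metathesis; it sets out from 20 and comes back at 25.
   - Allylboration of 20 with 2 under (S)-TRIP (Si face) gives the pinacol borate ester F1, which aqueous work-up converts into (4S,8R)-8-[(tert-butyldimethylsilyl)oxy]-9-[(4S,6R)-2,2-dimethyl-6-(2-phenylethyl)-1,3-dioxan-4-yl]non-1-en-5-yn-4-ol F2.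
   - Lindlar semi-hydrogenation (H2, Pd/CaCO3 poisoned with Pb(OAc)2, quinoline) gives the (4S,5Z)-dienol F3.
   - Acryloyl chloride and Et3N in CH2Cl2 at 0 °C give the acrylate F4.
   - Ring-closing metathesis with RuCl2(=CHPh)(PCy3)(H2IMes), the second-generation Grubbs catalyst, in CH2Cl2 at 40 °C closes the six-membered lactone through the terminal alkene and gives 25. The route resumes at step 14.

2. Step 7. Diastereocontrol may erode because catalyst control over a linear β-alkoxy aldehyde is only moderate, and some allenyl carbinol may form by the competing SE2 pathway. The fallback uses the allylboration already proven in step 4 and turns the allyl group into the propargyl group; it sets out from 13 and comes back at 17.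
   - Allylboration of 13 with 2 under (R)-TRIP gives the pinacol borate ester F5 and, after work-up, (2R)-1-[(4R,6R)-2,2-dimethyl-6-(2-phenylethyl)-1,3-dioxan-4-yl]pent-4-en-2-ol F6.
   - TBSOTf and 2,6-lutidine give the silyl ether F7.
   - Ozonolysis (O3, then PPh3) passes through the secondary ozonide F8 to (3S)-3-[(tert-butyldimethylsilyl)oxy]-4-[(4S,6R)-2,2-dimethyl-6-(2-phenylethyl)-1,3-dioxan-4-yl]butanal F9.
   - Ohira–Bestmann homologation (dimethyl (1-diazo-2-oxopropyl)phosphonate, K2CO3, MeOH) converts F9 into alkyne 17. The route resumes at step 9.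

3. Step 12. The free lactol may open to the (Z)-hydroxy enal, which can isomerise or dehydrate to a dienal, and part of the acetonide may be lost during hydrolysis. The fallback avoids accumulating the lactol; it sets out from 23 and comes back at 25.
   - Treatment of 23 with CrO3/H2SO4 in acetone at 0 °C (Jones oxidation, hexavalent chromium) hydrolyses the acetal and oxidises the hemiacetal as it forms, giving 25 directly.
   - This fallback makes no new compound (F0). The route resumes at step 14.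

**Further compounds**

F1 | step 10 | pinacol borate ester of F2 | C=CC[C@H](OB1OC(C)(C)C(C)(C)O1)C#CC[C@@H](O[Si](C)(C)C(C)(C)C)C[C@@H]2C[C@H](OC(C)(C)O2)CCc2ccccc2
F2 | step 10 | (4S,8R)-8-[(tert-butyldimethylsilyl)oxy]-9-[(4S,6R)-2,2-dimethyl-6-(2-phenylethyl)-1,3-dioxan-4-yl]non-1-en-5-yn-4-ol | C=CC[C@H](O)C#CC[C@@H](O[Si](C)(C)C(C)(C)C)C[C@@H]1C[C@H](OC(C)(C)O1)CCc1ccccc1
F3 | step 10 | (4S,5Z,8R)-8-[(tert-butyldimethylsilyl)oxy]-9-[(4S,6R)-2,2-dimethyl-6-(2-phenylethyl)-1,3-dioxan-4-yl]nona-1,5-dien-4-ol | C=CC[C@H](O)/C=C\C[C@@H](O[Si](C)(C)C(C)(C)C)C[C@@H]1C[C@H](OC(C)(C)O1)CCc1ccccc1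
F4 | step 10 | prop-2-enoate (acrylate) ester of F3 | C=CC[C@H](OC(=O)C=C)/C=C\C[C@@H](O[Si](C)(C)C(C)(C)C)C[C@@H]1C[C@H](OC(C)(C)O1)CCc1ccccc1
F5 | step 7 | pinacol borate ester of F6 | C=CC[C@@H](OB1OC(C)(C)C(C)(C)O1)C[C@@H]2C[C@H](OC(C)(C)O2)CCc2ccccc2
F6 | step 7 | (2R)-1-[(4R,6R)-2,2-dimethyl-6-(2-phenylethyl)-1,3-dioxan-4-yl]pent-4-en-2-ol | C=CC[C@@H](O)C[C@@H]1C[C@H](OC(C)(C)O1)CCc1ccccc1
F7 | step 7 | tert-butyl({(2R)-1-[(4S,6R)-2,2-dimethyl-6-(2-phenylethyl)-1,3-dioxan-4-yl]pent-4-en-2-yl}oxy)dimethylsilane | C=CC[C@@H](O[Si](C)(C)C(C)(C)C)C[C@@H]1C[C@H](OC(C)(C)O1)CCc1ccccc1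
F8 | step 7 | secondary ozonide of F7 (1,2,4-trioxolane, ring carbon unassigned) | C1(C[C@@H](O[Si](C)(C)C(C)(C)C)C[C@@H]2C[C@H](OC(C)(C)O2)CCc3ccccc3)OCOO1
F9 | step 7 | (3S)-3-[(tert-butyldimethylsilyl)oxy]-4-[(4S,6R)-2,2-dimethyl-6-(2-phenylethyl)-1,3-dioxan-4-yl]butanal | O=CC[C@@H](O[Si](C)(C)C(C)(C)C)C[C@@H]1C[C@H](OC(C)(C)O1)CCc1ccccc1
F0 | step 12 | none | none
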